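**Retrosynthetic overview**
1. Last step (C–C): remove the formyl group at C3 of the dihydroxy ring, i.e. Rieche formylation of the only free aromatic C–H of the depside.
2. Key disconnection: the depside acyl C–O bond, giving 2,4-dihydroxy-5,6-dimethylbenzaldehyde and methyl 4-hydroxy-2-methoxy-3,5,6-trimethylbenzoate, joined by oxidative esterification at the aldehyde oxidation level without protecting groups.
3. Phenol half: C–H hydroxylation of methyl 2-methoxy-3,5,6-trimethylbenzoate, from exhaustive O-methylation of the Kolbe–Schmitt acid of 2,4,5-trimethylphenol; the OMe/OH pattern follows from the order of events, not from a selective methylation.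
4. Aldehyde half: Vilsmeier formylation of 4,5-dimethylresorcinol.
5. Rings: none is formed; both benzene rings are bought intact and only decorated (convergent: 3 + 1 steps, then 2).

Assumption: the SMILES has no stereocentre and the hindered aryl ester is not configurationally stable, so the target is achiral and there is no enantiomer to control.
Reagent note: 4,5-dichlorophthaloyl peroxide is not a catalogue item; it is made in one operation from 4,5-dichlorophthaloyl chloride and sodium percarbonate (handle behind a shield) and is not counted as a route step.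

**Route**

Step 1
Reactants: 1 2,4,5-trimethylphenol
Product: 4 2-hydroxy-3,5,6-trimethylbenzoic acid, via sodium phenolate 2 (not isolated), via sodium carboxylate 3 (not isolated)
Conditions: NaOH (1.0 equiv), then dried; CO2 (50 bar), 150 °C, autoclave; aq. HCl
Reagents that add atoms: carbon dioxide (O=C=O)
Why: Kolbe–Schmitt carboxylation, in which the sodium phenolate takes up CO2 at the only free ortho carbon (the para position carries a methyl group), as in the thymol to o-thymotic acid case where the reacting carbon also has a methyl neighbour.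

Step 2
Reactants: 4 2-hydroxy-3,5,6-trimethylbenzoic acid
Product: 6 methyl 2-methoxy-3,5,6-trimethylbenzoate, via methyl ester 5 (not isolated)
Conditions: MeI (3 equiv), K2CO3 (3 equiv), DMF, 50 °C
Reagents that add atoms: iodomethane (CI)
Why: Double SN2 O-methylation (carboxylate alkylation, then Williamson etherification of the hydrogen-bonded phenol), which avoids the tetrahedral intermediate that blocks Fischer esterification of a 2,6-disubstituted benzoic acid and raises no regiochemical question because both acidic oxygens are to be methylated.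

Step 3
Reactants: 6 methyl 2-methoxy-3,5,6-trimethylbenzoate
Product: 8 methyl 4-hydroxy-2-methoxy-3,5,6-trimethylbenzoate, via aryl phthalate half-ester 7 (not isolated)
Conditions: 4,5-dichlorophthaloyl peroxide (1.3 equiv), HFIP, 23 → 40 °C; then MeOH/sat. aq. NaHCO3, 40 °C
Reagents that add atoms: 4,5-dichlorophthaloyl peroxide (O=C1OOC(=O)c2cc(Cl)c(Cl)cc12)
Why: Metal-free arene C–H oxygenation by a cyclic diacyl peroxide (reverse-rebound aroyloxylation) followed by bicarbonate cleavage of the aryl phthalate; the ring has a single C–H so no isomer can form, and the doubly ortho-substituted methyl ester is inert to NaHCO3/MeOH.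

Step 4
Reactants: 9 4,5-dimethylbenzene-1,3-diol (4,5-dimethylresorcinol)
Product: 11 2,4-dihydroxy-5,6-dimethylbenzaldehyde, via iminium chloride 10 (not isolated)
Conditions: (chloromethylene)dimethyliminium chloride (1.2 equiv), MeCN, 0 °C → rt; then H2O, 50 °C
Reagents that add atoms: (chloromethylene)dimethyliminium chloride (C[N+](C)=CCl.[Cl-]); water (O)
Why: Vilsmeier–Haack formylation, which attacks the resorcinol para to one OH and ortho to the other (C6) rather than between the two OH groups, the same selectivity as orcinol to orcylaldehyde.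

Step 5
Reactants: 11 2,4-dihydroxy-5,6-dimethylbenzaldehyde and 8 methyl 4-hydroxy-2-methoxy-3,5,6-trimethylbenzoate
Product: 14 methyl 4-[(2,4-dihydroxy-5,6-dimethylbenzoyl)oxy]-2-methoxy-3,5,6-trimethylbenzoate, via acyl azolium iodide 12 (not isolated), via quinoketene 13 (not isolated)
Conditions: 1,4-dimethyl-1,2,4-triazolium iodide (10 mol%), DBU (20 mol%), 3,3′,5,5′-tetra-tert-butyldiphenoquinone (1.1 equiv), 8 (1.5 equiv), THF, 4 Å MS, 40 °C, 11 added over 6 h
Reagents that add atoms: none
Why: Proposed new method: carbene-catalysed two-electron oxidation of the formyl group gives acyl azolium 12, whose ortho-phenol, once deprotonated, expels the small neutral carbene (E1cB) to give the linear, unhindered quinoketene 13, which the 2,6-dimethyl-type phenol 8 can reach although a tetrahedral pathway at this doubly ortho-substituted acyl carbon would be blocked; mis-acylation at the acidic 4-OH of 11 or 14 gives active esters (leaving-group pKa about 8) that the carbene returns to 12 and 13, so the acyl group is funnelled to the less acidic phenol 8, helped by slow addition of 11 and excess 8; the closest known reaction types are NHC-catalysed oxidative esterification of aldehydes with alcohols and simple phenols using the diphenoquinone oxidant and salicylate formation through quinoketenes from benzodioxinones, neither shown for an unprotected 2,4-dihydroxybenzaldehyde with a 2,6-disubstituted phenol to make a depside.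

Step 6
Reactants: 14 methyl 4-[(2,4-dihydroxy-5,6-dimethylbenzoyl)oxy]-2-methoxy-3,5,6-trimethylbenzoate
Product: 16 methyl 4-[(3-formyl-2,4-dihydroxy-5,6-dimethylbenzoyl)oxy]-2-methoxy-3,5,6-trimethylbenzoate, via chloro ether 15 (not isolated)
Conditions: Cl2CHOMe (1.5 equiv), TiCl4 (3 equiv), CH2Cl2, −10 → 0 °C; then 1 M HCl, 0 °C
Reagents that add atoms: dichloromethyl methyl ether (COC(Cl)Cl); water (O)
Why: Rieche formylation (Friedel–Crafts reaction of the chloromethoxycarbenium ion), in which titanium bound to the two phenols directs the electrophile to the only free aromatic C–H (C3, between the OH groups), the other ring being fully substituted, while the aryl ester, methyl ester and methyl ether tolerate TiCl4 at 0 °C; the product is the target.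

**Compound list**

1 | 2,4,5-trimethylphenol | Cc1cc(C)c(O)cc1C | starting material
2 | sodium 2,4,5-trimethylphenolate | Cc1cc(C)c([O-])cc1C.[Na+] | intermediate (not isolated)
3 | sodium 2-hydroxy-3,5,6-trimethylbenzoate | Cc1cc(C)c(O)c(C(=O)[O-])c1C.[Na+] | intermediate (not isolated)
4 | 2-hydroxy-3,5,6-trimethylbenzoic acid | Cc1cc(C)c(O)c(C(=O)O)c1C | intermediate
5 | methyl 2-hydroxy-3,5,6-trimethylbenzoate | COC(=O)c1c(O)c(C)cc(C)c1C | intermediate (not isolated)
6 | methyl 2-methoxy-3,5,6-trimethylbenzoate | COC(=O)c1c(OC)c(C)cc(C)c1C | intermediate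
7 | 4,5-dichloro-2-{[3-methoxy-4-(methoxycarbonyl)-2,5,6-trimethylphenoxy]carbonyl}benzoic acid | COC(=O)c1c(OC)c(C)c(OC(=O)c2cc(Cl)c(Cl)cc2C(=O)O)c(C)c1C | intermediate (not isolated)
8 | methyl 4-hydroxy-2-methoxy-3,5,6-trimethylbenzoate | COC(=O)c1c(OC)c(C)c(O)c(C)c1C | intermediate
9 | 4,5-dimethylbenzene-1,3-diol | Cc1cc(O)cc(O)c1C | starting material
10 | (2,4-dihydroxy-5,6-dimethylbenzylidene)dimethylammonium chloride | C[N+](C)=Cc1c(O)cc(O)c(C)c1C.[Cl-] | intermediate (not isolated)
11 | 2,4-dihydroxy-5,6-dimethylbenzaldehyde | Cc1c(C)c(C=O)c(O)cc1O | intermediate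
12 | 5-(2,4-dihydroxy-5,6-dimethylbenzoyl)-1,4-dimethyl-1H-1,2,4-triazol-4-ium iodide | CN1N=C[N+](C)=C1C(=O)c1c(C)c(C)c(O)cc1O.[I-] | intermediate (not isolated)
13 | 3-hydroxy-4,5-dimethyl-6-(oxomethylidene)cyclohexa-2,4-dien-1-one | O=C=C1C(=O)C=C(O)C(C)=C1C | intermediate (not isolated)
14 | methyl 4-[(2,4-dihydroxy-5,6-dimethylbenzoyl)oxy]-2-methoxy-3,5,6-trimethylbenzoate | COC(=O)c1c(C)c(C)c(OC(=O)c2c(C)c(C)c(O)cc2O)c(C)c1OC | intermediate
15 | methyl 4-({3-[chloro(methoxy)methyl]-2,4-dihydroxy-5,6-dimethylbenzoyl}oxy)-2-methoxy-3,5,6-trimethylbenzoate (racemic at the transient CHCl carbon) | COC(=O)c1c(C)c(C)c(OC(=O)c2c(C)c(C)c(O)c(C(Cl)OC)c2O)c(C)c1OC | intermediate (not isolated)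
16 | methyl 4-[(3-formyl-2,4-dihydroxy-5,6-dimethylbenzoyl)oxy]-2-methoxy-3,5,6-trimethylbenzoate (achiral) | COC(=O)c1c(C)c(C)c(OC(=O)c2c(C)c(C)c(O)c(C=O)c2O)c(C)c1OC | target

**Totals**

Total step count: 6 (steps 1–3 make 8, step 4 makes 11, steps 5–6 join and finish).
Longest linear sequence: 5 steps (1 → 4 → 6 → 8 → 14 → 16).

**Steps most likely to fail, with fallbacks**

Step 5 (the proposed new oxidative depside coupling) is the most likely to fail. The acidic 4-OH of 11 may be acylated faster than the hindered phenol 8, and the phenoxide form of 11 may be too electron-rich for the carbene to add. The fallback uses known chemistry and sets out from 11. Both phenols are benzylated (BnBr, K2CO3, DMF, 60 °C) to give 2,4-bis(benzyloxy)-5,6-dimethylbenzaldehyde F1. Pinnick oxidation (NaClO2, NaH2PO4, 2-methyl-2-butene, t-BuOH/H2O) gives 2,4-bis(benzyloxy)-5,6-dimethylbenzoic acid F2. This is condensed with 8 by trifluoroacetic anhydride in toluene at rt (mixed anhydride/acylium esterification, the classical method for hindered depsides) to give methyl 4-{[2,4-bis(benzyloxy)-5,6-dimethylbenzoyl]oxy}-2-methoxy-3,5,6-trimethylbenzoate F3. Hydrogenolysis (H2, Pd/C, EtOAc) then comes back to the route at 14. This replaces catalytic oxidation at the aldehyde level by acid activation with protecting groups, at a cost of three extra steps.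

Step 3 (C–H hydroxylation) is the second risk, because the para ester lowers the nucleophilicity of the single ring C–H and ipso attack next to the methoxy group could give dienone by-products. The fallback sets out from 6. Electrophilic bromination (Br2, AcOH, cat. Fe, rt; only one position is free) gives methyl 4-bromo-2-methoxy-3,5,6-trimethylbenzoate F4. Palladium-catalysed hydroxylation (Pd2(dba)3, tBuXPhos-type ligand, KOH, dioxane/H2O, 100 °C; the doubly ortho-substituted ester resists saponification) comes back at 8. This replaces direct C–H oxidation by halogenation and cross-coupling, at a cost of one extra step.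

Step 6 (late Rieche formylation) is the third risk, because TiCl4 could cleave the methyl ether ortho to the ester or attack the depside linkage on the most advanced material. The fallback sets out from 14 and avoids strong Lewis acid. Magnesium-phenolate-directed ortho-hydroxymethylation (MgCl2, Et3N, paraformaldehyde, MeCN, reflux; Casnati–Skattebøl conditions) gives methyl 4-{[2,4-dihydroxy-3-(hydroxymethyl)-5,6-dimethylbenzoyl]oxy}-2-methoxy-3,5,6-trimethylbenzoate F5. This is oxidised in the same flask by a second formaldehyde (Oppenauer-type hydride transfer) and comes back at 16. This replaces a Friedel–Crafts carbenium electrophile by phenolate addition to formaldehyde followed by an oxidation-level adjustment.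

**Further compounds**

F1 | step 5 | 2,4-bis(benzyloxy)-5,6-dimethylbenzaldehyde | O=Cc1c(OCc2ccccc2)cc(OCc2ccccc2)c(C)c1C
F2 | step 5 | 2,4-bis(benzyloxy)-5,6-dimethylbenzoic acid | OC(=O)c1c(OCc2ccccc2)cc(OCc2ccccc2)c(C)c1C
F3 | step 5 | methyl 4-{[2,4-bis(benzyloxy)-5,6-dimethylbenzoyl]oxy}-2-methoxy-3,5,6-trimethylbenzoate | COC(=O)c1c(C)c(C)c(OC(=O)c2c(C)c(C)c(OCc3ccccc3)cc2OCc2ccccc2)c(C)c1OC
F4 | step 3 | methyl 4-bromo-2-methoxy-3,5,6-trimethylbenzoate | COC(=O)c1c(OC)c(C)c(Br)c(C)c1C
F5 | step 6 | methyl 4-{[2,4-dihydroxy-3-(hydroxymethyl)-5,6-dimethylbenzoyl]oxy}-2-methoxy-3,5,6-trimethylbenzoate | COC(=O)c1c(C)c(C)c(OC(=O)c2c(C)c(C)c(O)c(CO)c2O)c(C)c1OC
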